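3 questions hang on one ratio, side product per target, so count what the grey run gives of it.

| flask | solid substrate | reagent | remark | time |
|---|---|---|---|---|
| grey | 0.46 M | 0.84 M | run made earlier |  |
| spring | 0.30 M | 0.600 M |  | 4.0 d |
| dusk | 0.30 M | 0.300 M |  | 4.0 d |
| autumn | 0.80 M | 3.00 M |  | 4.0 d |
| dawn | 0.42 M | 0.840 M |  | 4.0 d |
| winter | 0.10 M | 0.600 M |  | 4.0 d |
| noon | 0.80 M | 0.200 M |  | 4.0 d |

grey run (percent of the solid substrate charged)

| time / h | target / % | side product / % |
|---|---|---|
| 1.00 | 0 | 0 |
| 3.00 | 1 | 2 |
| 5.00 | 2 | 5 |
| 8.00 | 2 | 7 |
| 12.0 | 7 | 11 |
| 15.0 | 12 | 18 |
| 20.0 | 14 | 23 |

(standard deviation of a reading: 1.5 percentage points)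

- given per volume of solution although it is solid: solid substrate
- at the start none of the solid substrate is in solution
- what has only dissolved of solid substrate counts as not reacted
- a reading or a percentage of target counts all its forms, free or not

- all flasks from highest to lowest share of target in all that became target or side product, at 4.0 d (spring / dusk / autumn / dawn / winter / noon)
- the share of target in all that became target or side product of the flask you put first, at 4.0 d
- the share of target in all that became target or side product of the flask you put last, at 4.0 d

The flasks differ in reagent, but grey was run at a single charge of it. This reckoning therefore assumes that the side route takes one more reagent than the target route. The ratio then grows in proportion to [reagent], and the share of target is one over one plus that ratio.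

Before trusting the constant, test its inputs on noon, the flask with the least reagent. Both readings are percentages of grey's solid charge, so that charge cancels in their ratio. Raising the last target reading by its scatter moves the noon share by 2 percentage points, and raising the side product reading moves it by 1.3 points. If grey's [reagent] had averaged 0.7 of its charge, the share would move by 7.7 points, more than either reading does. So [reagent] is the input to watch.

The selectivity factor S, side product over target at the last grey reading per unit of grey's charged reagent, reads 1.96 L mol⁻¹. At the charged reagent it gives 71.9 % for noon and 14.6 % for autumn. Noon holds a quarter of an equivalent, so its [reagent] should fall and its share should end higher. This reckoning puts noon first, dusk second and autumn last.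

The forecast differs: autumn > dawn > spring > dusk > noon > winter, with top 74 % (60 % to 88 %) and low 27 % (15 % to 40 %). Its grounds included this: “I assume reagent affects both routes equally”.

The flasks give noon > dusk > spring > dawn > winter > autumn, with top 82.0 % and low 17.2 %.

    reagent + target ⇌ idle adduct, settled at all times (K = 12.0 L mol⁻¹)
    solid substrate ⇌ starting material, rate k2*(cs2 - [starting material]) while solid is left; crystals form when [starting material] > cs2 (solubility = 0.370 M, k = 0.0660 h⁻¹)
    starting material + reagent → target (k = 0.0530 L mol⁻¹ h⁻¹)
    starting material + 2 reagent → side product (k = 0.120 L² mol⁻² h⁻¹)

Just after the start of noon, starting material went to target 2.2 times as fast as to side product, where S at the charged reagent gives 2.56. By 0.636 d that ratio had risen to 2.9. For the neighbouring flask with 0.080 M of reagent and 16 % of it left unbound, S at the mean of charge and remainder gives 91.7 %, and that flask gives 91.3 %.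

The earlier runs and the new flask were computed from invented constants; noise was put on by code.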